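The data stem from a simulated flask with constants of no real substance, noise included.

**The question.** Which flask, delta or epsilon, ends with the larger excess of right-handed over left-handed substrate among what is left? They differ in time.

| setting | summer | spring | dawn | delta | epsilon |
|---|---|---|---|---|---|
| left-handed substrate | 0.80 M | 0.80 M | 0.40 M | 0.80 M | 0.80 M |
| right-handed substrate | 0.80 M | 0.80 M | 0.40 M | 0.80 M | 0.80 M |
| solid reagent | 0.88 M | 0.88 M | 0.88 M | 0.880 M | 0.880 M |
| catalyst | 8 mM | 12 mM | 16 mM | 16 mM | 16 mM |
| remark | run made earlier | run made earlier | run made earlier |  |  |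
| time |  |  |  | 10 min | 40 min |

- summer (time / min: right-handed substrate / %, left-handed substrate / %, left-handed product / %): 2.00: 49.9, 49.8, 0.5; 4.00: 50.2, 48.3, 0.7; 6.00: 49.2, 46.8, 2.7; 8.00: 49.1, 45.7, 4.1; 10.0: 48.8, 44.1, 5.3; 12.0: 49.0, 42.3, 6.9
- spring (time / min: right-handed substrate / %, left-handed substrate / %, left-handed product / %): 1.00: 49.9, 49.3, 0.7; 1.50: 49.7, 49.3, 0.5; 2.50: 49.9, 48.9, 0.9; 4.00: 49.8, 47.9, 2.9; 8.00: 48.5, 43.7, 5.8; 12.0: 48.1, 40.5, 9.0
- dawn (time / min: right-handed substrate / %, left-handed substrate / %, left-handed product / %): 2.50: 49.7, 48.6, 1.7; 5.00: 48.9, 45.8, 4.4; 8.00: 48.2, 41.4, 7.8; 10.0: 48.1, 38.9, 9.9; 12.0: 47.8, 37.1, 11.4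

(each reading ± 0.3 percentage points)

1. the winner by excess of right-handed substrate over left-handed substrate among what is left of the two; "neither" if no more than 2 percentage points parts them (delta / epsilon / neither)
2. excess of right-handed substrate over left-handed substrate among what is left of the two at the end, delta
3. excess of right-handed substrate over left-handed substrate among what is left of the two at the end, epsilon

- catalyst is single-handed; left-handed substrate and right-handed substrate are mirror images of each other, charged as a racemate, each of them at the stated concentration
- solid reagent is a solid; its amount is given per volume of the solution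
- at the start none of the solid reagent is in solution
- an excess is below zero if the other one leads

**First instants.** No solid reagent was in solution at the start, and the spring run had made 0.9% of left-handed product by 2.50 min. I read this lag as dissolving.

**The middle.** After the lag I took k, the fractional loss of left-handed substrate per minute. Dawn gave 0.0301 min⁻¹ and spring 0.0210 min⁻¹. Their ratio, 1.43, lay near the catalyst ratio, 1.33, although spring held 2.00 times dawn's substrate. So I took the loss as pseudo-first-order in substrate, with dissolved reagent roughly level. Dawn's last reading gave 6.63 for the selectivity factor s, the logarithm of the fraction of left-handed substrate left, f, over that of the right-handed, g. It is a rough reading, since that right-handed loss is few scatters wide. Then g = f^(1/s), and the excess is (g − f)/(g + f).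

**The end.** Dawn's line put the lag at 2.08 min. For delta, I reckoned f = 78.8%, g = 96.5% and an excess of 10.1%. For epsilon, f = 31.9%, g = 84.2% and an excess of 45.0%. At one reagent per substrate, epsilon uses 0.671 M, less than the 0.880 M charged.

**The forecast.** It named epsilon, with 8% for delta and 40% for epsilon, both below my figures. It saw the lag as “which fits the solid reagent having to dissolve first”.

**The flask.** The winner was epsilon: delta gave 9.28%, epsilon 44.0%. In delta the partner, the dissolved reagent, was made net 2.05 times as fast as it was used up after 3.19 min, and that ratio fell to 1.09 after 10.0 min, when the partner stood at 0.204 M. From epsilon's 32% of left-handed substrate left, s gives 84.2% right-handed against 82%. Moving delta's excess 5 points took 5.61 min or 14.2 min, or 6.57 mM or 27.8 mM of catalyst; a run there could prove the forecast wrong.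

    partner + catalyst + left-handed substrate → catalyst + left-handed product (k = 0.260 L² mol⁻² s⁻¹)
    partner + catalyst + right-handed substrate → catalyst + right-handed product (k = 0.0450 L² mol⁻² s⁻¹)
    left-handed product ⇌ right-handed product (k = 5.30 × 10⁻⁴ s⁻¹)
    solid reagent ⇌ partner, rate k4*(cs4 - [partner]) while solid is left; crystals form when [partner] > cs4 (solubility = 0.270 M, k = 0.00600 s⁻¹)
    catalyst ⇌ dormant form (K = 0.780, k = 0.0280 s⁻¹)

**Longer delta.** For delta left until 15 min, my line gives f = 67.8%, and s then gives an excess of 16.4%. The flask gave 15.2%.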